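**Retrosynthetic overview**

1. Ring labels: upper flavan = rings A (benzo), B (4-hydroxyphenyl), C (pyran); lower flavan = rings D (benzo), E (catechol), F (pyran). The last disconnections are the six benzyl ethers and then both C2–H/C3–OH pairs (four stereocenters), which go back to one double syn hydroboration of the bis(flav-2-ene) 22.
2. Ring F is disconnected at C2=C3 (carbonyl–olefin metathesis of an olefinic aryl ester): C2 becomes the ester carbon of a ring E benzoate and C3 the inner carbon of an allyl group on ring D.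
3. Enabling feature: in ring F, C2 bears only H, O1 (the phenol oxygen of ring D) and ring E, and C3 is joined through C4H2 to the ring D carbon ortho to O1. Ring F is therefore an ortho-allylphenyl benzoate at a higher oxidation level, and the cis H-2/HO-3 pair of the 2,3-trans flavan-3-ol is what syn H–B addition to C2=C3 gives.
4. The ester goes back to acid 15 and phenol 19. The ring C enol ether comes from cyclodehydration of a 2-hydroxyaryl β,β-diaryl ketone, whose only stereocenter (C4) is set by a rhodium-catalyzed asymmetric 1,4-addition of the ring E boronic acid 9 to chalcone 4 (rings A and B).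
5. Order of ring formation: the four benzene rings are bought; ring C is closed in step 6 (C–O bond), ring F in step 11 (C2–C3 bond).

Key step: step 11

Assumption: the face chosen by (S)-BINAP in step 5 and by IpcBH2 from (+)-α-pinene in step 12 is assigned by analogy with simple (E)-enones and 1-arylcycloalkenes; if either sense proves opposite, the enantiomeric ligand or reagent is used.

**Route**

Step 1
Reactants: 1 4-(benzyloxy)-2-hydroxybenzaldehyde
Product: 2 4-(benzyloxy)-2-(methoxymethoxy)benzaldehyde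
Conditions: MOMCl, K2CO3, acetone, reflux
Reagents that add atoms: chloromethyl methyl ether, COCCl
Why: Williamson etherification of the phenoxide; the MOM acetal keeps a free ortho-phenoxide from deactivating the enone in step 5 and is removed by the same acid that closes ring C in step 6.

Step 2
Reactants: 2 4-(benzyloxy)-2-(methoxymethoxy)benzaldehyde; 3 1-[4-(benzyloxy)phenyl]ethan-1-one
Product: 4 (E)-3-[4-(benzyloxy)-2-(methoxymethoxy)phenyl]-1-[4-(benzyloxy)phenyl]prop-2-en-1-one
Conditions: KOH, EtOH, rt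
Reagents that add atoms: none
Why: Claisen–Schmidt condensation of a non-enolizable aldehyde with the methyl ketone; E1cB dehydration should give the conjugated (E)-enone, and no stereocenter is formed.

Step 3
Reactants: 5 1,2-bis(benzyloxy)benzene
Product: 6 1,2-bis(benzyloxy)-4,5-dibromobenzene
Conditions: NBS (2.1 equiv), MeCN, rt, dark
Reagents that add atoms: N-bromosuccinimide, O=C1CCC(=O)N1Br
Why: electrophilic aromatic bromination in which each ether oxygen directs one bromine to its para position (C4 and C5), while the unactivated benzyl rings should not react.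

Step 4
Reactants: 6 1,2-bis(benzyloxy)-4,5-dibromobenzene
Product: 9 [4,5-bis(benzyloxy)-2-bromophenyl]boronic acid, via arylmagnesium chloride 7 (not isolated), via dimethyl arylboronate 8 (not isolated)
Conditions: iPrMgCl·LiCl (1.05 equiv), THF, −20 °C; B(OMe)3, −20 °C to rt; 1 M HCl
Reagents that add atoms: trimethyl borate, COB(OC)OC; water, O
Why: bromine–magnesium exchange is accelerated by the neighboring bromine and should stop after one exchange; below 0 °C the ortho-bromoaryl Grignard reagent does not collapse to an aryne and is trapped by the borate, which hydrolysis converts to the boronic acid.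

Step 5
Reactants: 4 (E)-3-[4-(benzyloxy)-2-(methoxymethoxy)phenyl]-1-[4-(benzyloxy)phenyl]prop-2-en-1-one; 9 [4,5-bis(benzyloxy)-2-bromophenyl]boronic acid
Product: 10 (3S)-3-[4-(benzyloxy)-2-(methoxymethoxy)phenyl]-3-[4,5-bis(benzyloxy)-2-bromophenyl]-1-[4-(benzyloxy)phenyl]propan-1-one
Conditions: [Rh(OH)((S)-BINAP)]2 (3 mol % Rh), 9 (2.5 equiv), 1,4-dioxane/H2O (10:1), 50 °C
Reagents that add atoms: none
Why: Hayashi–Miyaura asymmetric 1,4-addition, in which the aryl–rhodium species from transmetalation inserts the enone and the (S)-BINAP–rhodium complex selects the enone face, setting the diarylmethine carbon (future C4 of ring C) as (S); the aryl bromide is inert to monovalent rhodium and the hydroxo complex allows a mild temperature that limits protodeboronation.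

Step 6
Reactants: 10 (3S)-3-[4-(benzyloxy)-2-(methoxymethoxy)phenyl]-3-[4,5-bis(benzyloxy)-2-bromophenyl]-1-[4-(benzyloxy)phenyl]propan-1-one
Product: 12 (4S)-7-(benzyloxy)-2-[4-(benzyloxy)phenyl]-4-[4,5-bis(benzyloxy)-2-bromophenyl]-4H-chromene, via phenol ketone 11 (not isolated)
Conditions: HCl (cat.), MeOH/THF, 45 °C; then PPTS (cat.), toluene, 4 Å MS, 80 °C, under argon
Reagents that add atoms: none
Why: acid-catalyzed acetal cleavage frees the phenol, which adds to the ketone (6-exo-trig hemiketal formation), and dehydration under water removal should give the 2-aryl-4H-chromene of ring C; C4 is not epimerizable under these mild conditions and its descriptor changes only through priorities.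

Step 7
Reactants: 12 (4S)-7-(benzyloxy)-2-[4-(benzyloxy)phenyl]-4-[4,5-bis(benzyloxy)-2-bromophenyl]-4H-chromene
Product: 15 4,5-bis(benzyloxy)-2-{(4R)-7-(benzyloxy)-2-[4-(benzyloxy)phenyl]-4H-chromen-4-yl}benzoic acid, via aryllithium 13 (not isolated), via lithium carboxylate 14 (not isolated)
Conditions: t-BuLi (2.1 equiv), THF, −78 °C; CO2; AcOH (3 equiv), −78 °C to rt
Reagents that add atoms: carbon dioxide, O=C=O
Why: bromine–lithium exchange followed by carboxylation; the enol ether and benzyl ethers are inert at −78 °C, C4–H is not acidic because its anion would be an antiaromatic pyranyl anion, and protonation with acetic acid spares the acid-labile enol ether.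

Step 8
Reactants: 16 3-(benzyloxy)phenol
Product: 17 5-(benzyloxy)-2-iodophenol
Conditions: I2, NaHCO3, THF/H2O, 0 °C
Reagents that add atoms: iodine, [I][I]
Why: electrophilic iodination of the phenoxide at the less hindered ortho position, which is also para to the benzyloxy group; this fixes the site of the allyl group without the regioisomer problem of an aromatic Claisen rearrangement.

Step 9
Reactants: 17 5-(benzyloxy)-2-iodophenol; 18 4,4,5,5-tetramethyl-2-(prop-2-en-1-yl)-1,3,2-dioxaborolane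
Product: 19 5-(benzyloxy)-2-(prop-2-en-1-yl)phenol
Conditions: Pd(PPh3)4 (5 mol %), CsF, THF, reflux
Reagents that add atoms: none
Why: Suzuki–Miyaura allyl–aryl cross-coupling under fluoride activation; the free phenol is tolerated and the allyl group enters at the carbon that carried iodine.

Step 10
Reactants: 15 4,5-bis(benzyloxy)-2-{(4R)-7-(benzyloxy)-2-[4-(benzyloxy)phenyl]-4H-chromen-4-yl}benzoic acid; 19 5-(benzyloxy)-2-(prop-2-en-1-yl)phenol
Product: 20 5-(benzyloxy)-2-(prop-2-en-1-yl)phenyl 4,5-bis(benzyloxy)-2-{(4R)-7-(benzyloxy)-2-[4-(benzyloxy)phenyl]-4H-chromen-4-yl}benzoate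
Conditions: DCC, DMAP (cat.), CH2Cl2, 0 °C to rt
Reagents that add atoms: none
Why: Steglich esterification under neutral conditions that leave the ring C enol ether untouched; the acid is used at once and no stereocenter is affected.

Step 11
Reactants: 20 5-(benzyloxy)-2-(prop-2-en-1-yl)phenyl 4,5-bis(benzyloxy)-2-{(4R)-7-(benzyloxy)-2-[4-(benzyloxy)phenyl]-4H-chromen-4-yl}benzoate
Product: 22 (4R)-7-(benzyloxy)-2-[4-(benzyloxy)phenyl]-4-{4,5-bis(benzyloxy)-2-[7-(benzyloxy)-4H-chromen-2-yl]phenyl}-4H-chromene, via titanium alkylidene 21 (not isolated)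
Conditions: TiCl4, Zn, PbCl2 (cat.), TMEDA, CH3CHBr2, THF/CH2Cl2, 0 to 65 °C
Reagents that add atoms: none
Why: Zn reduces TiCl4 in the presence of CH3CHBr2 to a titanium ethylidene, which exchanges with the allyl alkene (propene lost) to give alkylidene 21; [2+2] addition of its carbon (C3) to the ester carbonyl (C2) and cycloreversion of the oxatitanacyclobutane then give the C2=C3 enol ether and a Ti=O bond. The closest known reaction type is the Takai–Utimoto olefinic-ester cyclization to six- and seven-membered cyclic enol ethers; the stepwise variant (ester methylenation, then ring-closing metathesis) is known for 2-allylphenyl benzoates. Ring F is closed as a six-membered ring in the exo sense with respect to the carbonyl group (6-exo-trig, ring-closing carbonyl–olefin metathesis), with O1 and C4 already in place. No stereocenter is formed, and C4 of ring C is safe because the medium is basic and aprotic. The step needs the alkene to react before the ester is ethylidenated from outside and needs the ring C enol ether to stay out: the benzoate is hindered by its ortho substituent, the ring C alkene is trisubstituted, and the allyl group is the only terminal alkene. The precursor is shaped for this by carrying C2 at the ester oxidation level, which the hydroboration of step 12 brings back to the ether level.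

Step 12
Reactants: 22 (4R)-7-(benzyloxy)-2-[4-(benzyloxy)phenyl]-4-{4,5-bis(benzyloxy)-2-[7-(benzyloxy)-4H-chromen-2-yl]phenyl}-4H-chromene
Product: 24 (2R,3S,4R)-7-(benzyloxy)-2-[4-(benzyloxy)phenyl]-4-{4,5-bis(benzyloxy)-2-[(2R,3S)-7-(benzyloxy)-3-hydroxy-3,4-dihydro-2H-chromen-2-yl]phenyl}-3,4-dihydro-2H-chromen-3-ol, via bis(isopinocampheylboryl) adduct 23 (not isolated)
Conditions: IpcBH2 from (+)-α-pinene (4 equiv), THF, −25 to 0 °C; then NaOH, H2O2, 0 °C to rt
Reagents that add atoms: hydrogen peroxide, OO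
Why: Brown asymmetric hydroboration–oxidation, in which H–B adds syn across each C2=C3 with boron at C3 (β to O1, remote from the aryl group) so that oxidation with retention gives the 2,3-trans pattern; at ring C the borane should enter anti to the C4 aryl group and at ring F the face is chosen by the reagent as for 1-arylcycloalkenes, both rings needing the same (2R,3S) sense so that reagent and substrate control are matched.

Step 13
Reactants: 24 (2R,3S,4R)-7-(benzyloxy)-2-[4-(benzyloxy)phenyl]-4-{4,5-bis(benzyloxy)-2-[(2R,3S)-7-(benzyloxy)-3-hydroxy-3,4-dihydro-2H-chromen-2-yl]phenyl}-3,4-dihydro-2H-chromen-3-ol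
Product: 25 (2R,3S,4R)-4-{2-[(2R,3S)-3,7-dihydroxy-3,4-dihydro-2H-chromen-2-yl]-4,5-dihydroxyphenyl}-2-(4-hydroxyphenyl)-3,4-dihydro-2H-chromene-3,7-diol
Conditions: H2 (1 atm), Pd(OH)2/C, EtOAc/MeOH, rt
Reagents that add atoms: none
Why: heterogeneous hydrogenolysis of the six benzyl aryl ethers; under neutral conditions at 1 atm the O1–C2 bonds of both flavan rings and the C4–aryl bond should survive, and no stereocenter is affected.

**Compound list**

1 | 4-(benzyloxy)-2-hydroxybenzaldehyde | O=Cc1ccc(OCc2ccccc2)cc1O | starting material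
2 | 4-(benzyloxy)-2-(methoxymethoxy)benzaldehyde | COCOc1cc(OCc2ccccc2)ccc1C=O | intermediate
3 | 1-[4-(benzyloxy)phenyl]ethan-1-one | CC(=O)c1ccc(OCc2ccccc2)cc1 | starting material
4 | (E)-3-[4-(benzyloxy)-2-(methoxymethoxy)phenyl]-1-[4-(benzyloxy)phenyl]prop-2-en-1-one | COCOc1cc(OCc2ccccc2)ccc1/C=C/C(=O)c1ccc(OCc2ccccc2)cc1 | intermediate
5 | 1,2-bis(benzyloxy)benzene | c1ccc(cc1)COc1ccccc1OCc1ccccc1 | starting material
6 | 1,2-bis(benzyloxy)-4,5-dibromobenzene | Brc1cc(OCc2ccccc2)c(OCc2ccccc2)cc1Br | intermediate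
7 | [4,5-bis(benzyloxy)-2-bromophenyl]magnesium chloride | Cl[Mg]c1cc(OCc2ccccc2)c(OCc2ccccc2)cc1Br | intermediate
8 | dimethyl [4,5-bis(benzyloxy)-2-bromophenyl]boronate | COB(OC)c1cc(OCc2ccccc2)c(OCc2ccccc2)cc1Br | intermediate
9 | [4,5-bis(benzyloxy)-2-bromophenyl]boronic acid | OB(O)c1cc(OCc2ccccc2)c(OCc2ccccc2)cc1Br | intermediate
10 | (3S)-3-[4-(benzyloxy)-2-(methoxymethoxy)phenyl]-3-[4,5-bis(benzyloxy)-2-bromophenyl]-1-[4-(benzyloxy)phenyl]propan-1-one | COCOc1cc(OCc2ccccc2)ccc1[C@@H](c1cc(OCc2ccccc2)c(OCc2ccccc2)cc1Br)CC(=O)c1ccc(OCc2ccccc2)cc1 | intermediate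
11 | (3S)-3-[4-(benzyloxy)-2-hydroxyphenyl]-3-[4,5-bis(benzyloxy)-2-bromophenyl]-1-[4-(benzyloxy)phenyl]propan-1-one | Oc1cc(OCc2ccccc2)ccc1[C@@H](c1cc(OCc2ccccc2)c(OCc2ccccc2)cc1Br)CC(=O)c1ccc(OCc2ccccc2)cc1 | intermediate
12 | (4S)-7-(benzyloxy)-2-[4-(benzyloxy)phenyl]-4-[4,5-bis(benzyloxy)-2-bromophenyl]-4H-chromene | O1c2cc(OCc3ccccc3)ccc2[C@@H](c2cc(OCc3ccccc3)c(OCc3ccccc3)cc2Br)C=C1c1ccc(OCc2ccccc2)cc1 | intermediate
13 | aryllithium from 12 (Li in place of Br; same arrangement at C4) | O1c2cc(OCc3ccccc3)ccc2[C@@H](c2cc(OCc3ccccc3)c(OCc3ccccc3)cc2[Li])C=C1c1ccc(OCc2ccccc2)cc1 | intermediate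
14 | lithium salt of acid 15 | O1c2cc(OCc3ccccc3)ccc2[C@@H](c2cc(OCc3ccccc3)c(OCc3ccccc3)cc2C(=O)O[Li])C=C1c1ccc(OCc2ccccc2)cc1 | intermediate
15 | 4,5-bis(benzyloxy)-2-{(4R)-7-(benzyloxy)-2-[4-(benzyloxy)phenyl]-4H-chromen-4-yl}benzoic acid | O1c2cc(OCc3ccccc3)ccc2[C@@H](c2cc(OCc3ccccc3)c(OCc3ccccc3)cc2C(=O)O)C=C1c1ccc(OCc2ccccc2)cc1 | intermediate
16 | 3-(benzyloxy)phenol | Oc1cccc(OCc2ccccc2)c1 | starting material
17 | 5-(benzyloxy)-2-iodophenol | Oc1cc(OCc2ccccc2)ccc1I | intermediate
18 | 4,4,5,5-tetramethyl-2-(prop-2-en-1-yl)-1,3,2-dioxaborolane | C=CCB1OC(C)(C)C(C)(C)O1 | starting material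
19 | 5-(benzyloxy)-2-(prop-2-en-1-yl)phenol | Oc1cc(OCc2ccccc2)ccc1CC=C | intermediate
20 | 5-(benzyloxy)-2-(prop-2-en-1-yl)phenyl 4,5-bis(benzyloxy)-2-{(4R)-7-(benzyloxy)-2-[4-(benzyloxy)phenyl]-4H-chromen-4-yl}benzoate | O1c2cc(OCc3ccccc3)ccc2[C@@H](c2cc(OCc3ccccc3)c(OCc3ccccc3)cc2C(=O)Oc2cc(OCc3ccccc3)ccc2CC=C)C=C1c1ccc(OCc2ccccc2)cc1 | intermediate
21 | titanium alkylidene of 20 (terminal CH2 of the allyl group replaced by TiCl2; formal representation) | O1c2cc(OCc3ccccc3)ccc2[C@@H](c2cc(OCc3ccccc3)c(OCc3ccccc3)cc2C(=O)Oc2cc(OCc3ccccc3)ccc2CC=[Ti](Cl)Cl)C=C1c1ccc(OCc2ccccc2)cc1 | intermediate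
22 | (4R)-7-(benzyloxy)-2-[4-(benzyloxy)phenyl]-4-{4,5-bis(benzyloxy)-2-[7-(benzyloxy)-4H-chromen-2-yl]phenyl}-4H-chromene | O1c2cc(OCc3ccccc3)ccc2[C@@H](c2cc(OCc3ccccc3)c(OCc3ccccc3)cc2C2=CCc3ccc(OCc4ccccc4)cc3O2)C=C1c1ccc(OCc2ccccc2)cc1 | intermediate
23 | bis-borane adduct of 22 (24 with each C3–OH replaced by C3–BH(isopinocampheyl); same spatial arrangement as 24) | c1ccccc1COc1ccc([C@H]2Oc3cc(OCc4ccccc4)ccc3[C@@H](c3cc(OCc4ccccc4)c(OCc4ccccc4)cc3[C@H]3Oc4cc(OCc5ccccc5)ccc4C[C@@H]3B[C@@H]3C[C@@H]4C[C@H]([C@H]3C)C4(C)C)[C@@H]2B[C@@H]2C[C@@H]3C[C@H]([C@H]2C)C3(C)C)cc1 | intermediate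
24 | (2R,3S,4R)-7-(benzyloxy)-2-[4-(benzyloxy)phenyl]-4-{4,5-bis(benzyloxy)-2-[(2R,3S)-7-(benzyloxy)-3-hydroxy-3,4-dihydro-2H-chromen-2-yl]phenyl}-3,4-dihydro-2H-chromen-3-ol | c1ccccc1COc1ccc([C@H]2Oc3cc(OCc4ccccc4)ccc3[C@@H](c3cc(OCc4ccccc4)c(OCc4ccccc4)cc3[C@H]3Oc4cc(OCc5ccccc5)ccc4C[C@@H]3O)[C@@H]2O)cc1 | intermediate
25 | (2R,3S,4R)-4-{2-[(2R,3S)-3,7-dihydroxy-3,4-dihydro-2H-chromen-2-yl]-4,5-dihydroxyphenyl}-2-(4-hydroxyphenyl)-3,4-dihydro-2H-chromene-3,7-diol (CNP0275373.1) | Oc1ccc([C@H]2Oc3cc(O)ccc3[C@@H](c3cc(O)c(O)cc3[C@H]3Oc4cc(O)ccc4C[C@@H]3O)[C@@H]2O)cc1 | target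

**Step count and risks**

Total step count: 13. Longest linear sequence: 9 steps (1, 2, 5, 6, 7, 10, 11, 12, 13).

Steps most likely to fail:

Step 11. The titanium ethylidene may ethylidenate the hindered benzoate from outside before it engages the allyl group, so that an acyclic enol ether forms instead of ring F, or the low-valent titanium may cleave the aryl ester reductively. The fallback separates carbonyl olefination from ring closure. It sets out from 20: Petasis methylenation (Cp2TiMe2, toluene, 75 °C, dark) should give the acyclic enol ether diene F1, and ring-closing metathesis of F1 with the second-generation Hoveyda–Grubbs catalyst (toluene, 80 °C, ethene purged) forms the same C2=C3 bond and returns to the route at 22.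

Step 12. Reagent control at ring F may be eroded because the bulky ortho substituent twists ring E out of the enol ether plane. The first-formed dialkylborane may also hydroborate the second enol ether through a tether, and the C3 borane may undergo β-elimination with ring opening. The fallback treats the two rings in separate operations. It sets out from 12: hydroboration with BH3·SMe2 (THF, 0 °C; NaOH, H2O2), controlled by the C4 aryl group alone, should give the bromo flavan-3-ol F2, and benzylation (NaH, BnBr, DMF) its 3-O-benzyl ether F3. Bromine–lithium exchange and carboxylation as in step 7 give the benzoic acid F4, Steglich esterification with 19 gives the allylphenyl ester F5, and the olefinic-ester cyclization of step 11 gives the ring F enol ether F6. Hydroboration of this single enol ether with IpcBH2 and oxidation give the heptabenzyl flavan-3-ol F7; any ring F epimer is a diastereomer and can be removed by chromatography. Hydrogenolysis of the seven benzyl ethers returns to the route at 25.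

Step 5. Transmetalation of the ortho-bromo boronic acid may be slow and lose out to protodeboronation, and the electron-rich β-aryl enone may insert sluggishly, so that conversion or enantioselectivity falls short. The fallback exchanges the roles of the two aryl groups, so that the bromine sits on the enone. It sets out from 6, 3 and 17: the Grignard reagent 7 from 6 is trapped with DMF to give 4,5-bis(benzyloxy)-2-bromobenzaldehyde F8, and Claisen–Schmidt condensation of F8 with 3 gives the bromo chalcone F9. Phenol 17 is converted to the MOM ether F10 (MOMCl, K2CO3) and then, by iodine–magnesium exchange with iPrMgCl·LiCl, B(OMe)3 and aqueous NH4Cl, to the boronic acid F11. Rhodium-catalyzed addition of F11 to F9 with (R)-BINAP (the opposite ligand, because the entering aryl group is now ring A) returns to the route at 10.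

**Further compounds**

F1 | step 11 | (4R)-7-(benzyloxy)-2-[4-(benzyloxy)phenyl]-4-[4,5-bis(benzyloxy)-2-{1-[5-(benzyloxy)-2-(prop-2-en-1-yl)phenoxy]ethenyl}phenyl]-4H-chromene | O1c2cc(OCc3ccccc3)ccc2[C@@H](c2cc(OCc3ccccc3)c(OCc3ccccc3)cc2C(=C)Oc2cc(OCc3ccccc3)ccc2CC=C)C=C1c1ccc(OCc2ccccc2)cc1
F2 | step 12 | (2R,3S,4S)-7-(benzyloxy)-2-[4-(benzyloxy)phenyl]-4-[4,5-bis(benzyloxy)-2-bromophenyl]-3,4-dihydro-2H-chromen-3-ol | c1ccccc1COc1ccc([C@H]2Oc3cc(OCc4ccccc4)ccc3[C@@H](c3cc(OCc4ccccc4)c(OCc4ccccc4)cc3Br)[C@@H]2O)cc1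
F3 | step 12 | (2R,3S,4S)-3,7-bis(benzyloxy)-2-[4-(benzyloxy)phenyl]-4-[4,5-bis(benzyloxy)-2-bromophenyl]-3,4-dihydro-2H-chromene | c1ccccc1COc1ccc([C@H]2Oc3cc(OCc4ccccc4)ccc3[C@@H](c3cc(OCc4ccccc4)c(OCc4ccccc4)cc3Br)[C@@H]2OCc2ccccc2)cc1
F4 | step 12 | 4,5-bis(benzyloxy)-2-{(2R,3S,4R)-3,7-bis(benzyloxy)-2-[4-(benzyloxy)phenyl]-3,4-dihydro-2H-chromen-4-yl}benzoic acid | c1ccccc1COc1ccc([C@H]2Oc3cc(OCc4ccccc4)ccc3[C@@H](c3cc(OCc4ccccc4)c(OCc4ccccc4)cc3C(=O)O)[C@@H]2OCc2ccccc2)cc1
F5 | step 12 | 5-(benzyloxy)-2-(prop-2-en-1-yl)phenyl 4,5-bis(benzyloxy)-2-{(2R,3S,4R)-3,7-bis(benzyloxy)-2-[4-(benzyloxy)phenyl]-3,4-dihydro-2H-chromen-4-yl}benzoate | c1ccccc1COc1ccc([C@H]2Oc3cc(OCc4ccccc4)ccc3[C@@H](c3cc(OCc4ccccc4)c(OCc4ccccc4)cc3C(=O)Oc3cc(OCc4ccccc4)ccc3CC=C)[C@@H]2OCc2ccccc2)cc1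
F6 | step 12 | (2R,3S,4R)-3,7-bis(benzyloxy)-2-[4-(benzyloxy)phenyl]-4-{4,5-bis(benzyloxy)-2-[7-(benzyloxy)-4H-chromen-2-yl]phenyl}-3,4-dihydro-2H-chromene | c1ccccc1COc1ccc([C@H]2Oc3cc(OCc4ccccc4)ccc3[C@@H](c3cc(OCc4ccccc4)c(OCc4ccccc4)cc3C3=CCc4ccc(OCc5ccccc5)cc4O3)[C@@H]2OCc2ccccc2)cc1
F7 | step 12 | (2R,3S)-7-(benzyloxy)-2-{4,5-bis(benzyloxy)-2-[(2R,3S,4R)-3,7-bis(benzyloxy)-2-[4-(benzyloxy)phenyl]-3,4-dihydro-2H-chromen-4-yl]phenyl}-3,4-dihydro-2H-chromen-3-ol | c1ccccc1COc1ccc([C@H]2Oc3cc(OCc4ccccc4)ccc3[C@@H](c3cc(OCc4ccccc4)c(OCc4ccccc4)cc3[C@H]3Oc4cc(OCc5ccccc5)ccc4C[C@@H]3O)[C@@H]2OCc2ccccc2)cc1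
F8 | step 5 | 4,5-bis(benzyloxy)-2-bromobenzaldehyde | O=Cc1cc(OCc2ccccc2)c(OCc2ccccc2)cc1Br
F9 | step 5 | (E)-3-[4,5-bis(benzyloxy)-2-bromophenyl]-1-[4-(benzyloxy)phenyl]prop-2-en-1-one | O=C(/C=C/c1cc(OCc2ccccc2)c(OCc2ccccc2)cc1Br)c1ccc(OCc2ccccc2)cc1
F10 | step 5 | 4-(benzyloxy)-1-iodo-2-(methoxymethoxy)benzene | COCOc1cc(OCc2ccccc2)ccc1I
F11 | step 5 | [4-(benzyloxy)-2-(methoxymethoxy)phenyl]boronic acid | COCOc1cc(OCc2ccccc2)ccc1B(O)O
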